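## Retrosynthetic overview

1. Key step, last: both dihydropyran rings are closed together by two C–O bonds, each from the hydroxyl next to an acyl group onto the neighbouring prenyl alkene of an open bis-prenyl dimer. The acyl groups direct this closure, and it is the proposed new reaction.
2. The dimer is cut at the bridge carbon. Ring B (isobutyryl) carries the 6-methylheptyl unit as a benzylic sulfone, which releases an ortho-quinone methide under base; ring A ((R)-2-methylbutanoyl) adds to it under a chiral squaramide, which sets the bridge stereocentre.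
3. Each ring is a C-prenylated acylphloroglucinol, made from phloroglucinol by Friedel–Crafts acylation and then C-prenylation. The acyl stereocentre is bought with (R)-2-methylbutanoic acid.
4. Ring order: the two benzene rings come from phloroglucinol; the two pyran rings are formed last, in one operation.

Assumption: (R)-2-methylbutanoic acid (98% ee or better), 6-methylheptanal and p-toluenesulfinic acid are taken as commercially available.

## Route

Step 1
Reactants: 1 benzene-1,3,5-triol (phloroglucinol); 2 2-methylpropanoyl chloride (isobutyryl chloride)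
Product: 3 2-methyl-1-(2,4,6-trihydroxyphenyl)propan-1-one
Conditions: AlCl3 (4 equiv), CH2Cl2/MeNO2, 0 to 40 °C; then ice, 1 M HCl
Reagents that add atoms: none
Why: Friedel–Crafts C-acylation of the very electron-rich, threefold-symmetric arene stops at the mono-ketone because the aluminium-chelated acyl group deactivates the ring; no stereocentre is formed.

Step 2
Reactants: 3 2-methyl-1-(2,4,6-trihydroxyphenyl)propan-1-one; 4 1-bromo-3-methylbut-2-ene (prenyl bromide)
Product: 5 2-methyl-1-[2,4,6-trihydroxy-3-(3-methylbut-2-en-1-yl)phenyl]propan-1-one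
Conditions: 4 (1.0 equiv), 10% aq. KOH, 0 °C; then 1 M HCl; chromatography
Reagents that add atoms: none
Why: C-alkylation of the phloroglucinolate (an ambident vinylogous enolate) by an allylic bromide in water, where hydrogen bonding to the phenolate oxygens favours attack at carbon; the two free ring positions of 3 are equivalent, so only the degree of prenylation has to be held (1 equiv, 0 °C) and di-prenyl material is removed on silica.

Step 3
Reactants: 1 benzene-1,3,5-triol (phloroglucinol); 6 (2R)-2-methylbutanoic acid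
Product: 8 (2R)-2-methyl-1-(2,4,6-trihydroxyphenyl)butan-1-one, via (2R)-2-methylbutanoyl chloride 7 (not isolated)
Conditions: 6, (COCl)2 (1.1 equiv), DMF (cat.), CH2Cl2, 0 °C to rt; then 1, AlCl3 (4 equiv), CH2Cl2/MeNO2, 0 °C to rt; ice, 1 M HCl
Reagents that add atoms: none
Why: acid chloride formation followed by low-temperature Friedel–Crafts acylation; the stereocentre comes unchanged from the chiral-pool acid 6, since the aluminium-chelated aryl ketone should not enolise at or below room temperature (ee of 8 checked by chiral HPLC).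

Step 4
Reactants: 8 (2R)-2-methyl-1-(2,4,6-trihydroxyphenyl)butan-1-one; 4 1-bromo-3-methylbut-2-ene (prenyl bromide)
Product: 9 (2R)-2-methyl-1-[2,4,6-trihydroxy-3-(3-methylbut-2-en-1-yl)phenyl]butan-1-one
Conditions: 4 (1.0 equiv), 10% aq. KOH, 0 °C; then 1 M HCl; chromatography
Reagents that add atoms: none
Why: the same phenolate C-prenylation as in step 2; the α-stereocentre survives because the ketone of the di-anionic phloroglucinolate is a vinylogous carboxylate and is not enolised further at 0 °C.

Step 5
Reactants: 5 2-methyl-1-[2,4,6-trihydroxy-3-(3-methylbut-2-en-1-yl)phenyl]propan-1-one; 10 6-methylheptanal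
Product: 12 2-methyl-1-[2,4,6-trihydroxy-3-(3-methylbut-2-en-1-yl)-5-[6-methyl-1-(4-methylbenzenesulfonyl)heptyl]phenyl]propan-1-one (racemic at the sulfonyl-bearing carbon), via benzylic carbinol 11 (not isolated)
Conditions: 10 (1.3 equiv), p-toluenesulfinic acid (1.5 equiv), MgSO4, CH2Cl2, 0 °C to rt
Reagents that add atoms: p-toluenesulfinic acid, Cc1ccc(cc1)S(=O)O
Why: three-component hydroxyalkylation–sulfination of the kind used to make 2-(1-tosylalkyl)phenols, in which the aldehyde hydroxyalkylates the single free ring position to carbinol 11 and the sulfinic acid then replaces the benzylic hydroxyl in an acid-promoted SN1-type substitution (sulfinate attacks through sulfur on the benzylic cation stabilised by the flanking hydroxyls); excess sulfinic acid outcompetes a second molecule of 5 for that cation, and the new carbon centre is left racemic because step 6 erases it.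

Step 6
Reactants: 12 2-methyl-1-[2,4,6-trihydroxy-3-(3-methylbut-2-en-1-yl)-5-[6-methyl-1-(4-methylbenzenesulfonyl)heptyl]phenyl]propan-1-one; 9 (2R)-2-methyl-1-[2,4,6-trihydroxy-3-(3-methylbut-2-en-1-yl)phenyl]butan-1-one
Product: 14 (2R)-2-methyl-1-[2,4,6-trihydroxy-3-(3-methylbut-2-en-1-yl)-5-[(1R)-6-methyl-1-[2,4,6-trihydroxy-3-(3-methylbut-2-en-1-yl)-5-(2-methylpropanoyl)phenyl]heptyl]phenyl]butan-1-one, via ortho-quinone methide 13 (not isolated)
Conditions: 3-{[3,5-bis(trifluoromethyl)phenyl]amino}-4-[(6′-methoxycinchonan-9-yl)amino]cyclobut-3-ene-1,2-dione (quinidine- or quinine-derived 9-epi squaramide, 10 mol%; pseudoenantiomer chosen for the bridge configuration of 14), Na2CO3 (10% aq., 1.2 equiv), CHCl3, 0 °C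
Reagents that add atoms: none
Why: base-triggered 1,4-elimination of sulfinate from 12 releases 13, which the squaramide binds by double hydrogen bonding at its carbonyl while the quinuclidine nitrogen holds the acidic C-nucleophile 9 (attack at its only free ring carbon), an organocatalytic enantioselective conjugate (Friedel–Crafts-type) addition to an ortho-quinone methide made in situ; the bridge stereocentre is set by the catalyst shielding one face of 13, and the distant (R)-acyl centre is untouched.

Step 7
Reactants: 14 (2R)-2-methyl-1-[2,4,6-trihydroxy-3-(3-methylbut-2-en-1-yl)-5-[(1R)-6-methyl-1-[2,4,6-trihydroxy-3-(3-methylbut-2-en-1-yl)-5-(2-methylpropanoyl)phenyl]heptyl]phenyl]butan-1-one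
Product: 17 (2R)-1-[6-[(1R)-1-[5,7-dihydroxy-2,2-dimethyl-8-(2-methylpropanoyl)-3,4-dihydro-2H-chromen-6-yl]-6-methylheptyl]-5,7-dihydroxy-2,2-dimethyl-3,4-dihydro-2H-chromen-8-yl]-2-methylbutan-1-one (the target), via ring A monochroman 15 (not isolated), via ring B monochroman 16 (not isolated)
Conditions: SnCl4 (2.2 equiv), 2,6-di-tert-butyl-4-methylpyridine (0.2 equiv), CH2Cl2, −78 to −40 °C; sat. aq. NaHCO3
Reagents that add atoms: none
Why: Proposed new method: each 2-acylphenol unit of 14 binds SnCl4 as a six-membered chelate through the ketone oxygen and one flanking hydroxyl, and only the hydroxyl lying between the acyl and the prenyl group thereby becomes a tin-acidified proton (a Lewis acid-assisted Brønsted acid) held within reach of the alkene, so the proton passes through a six-membered transition state to the CH carbon of the prenyl group and the same tin-bound oxygen closes on the tertiary cation to give the 8-acyl chroman, whereas the hydroxyl para to the acyl group cannot chelate and is not acidified, and the chelate at the hydroxyl next to the bridge has no alkene in reach and merely re-equilibrates; the closest known reaction types are SnCl4–phenol Lewis acid-assisted Brønsted acid cyclisations of 2-(polyprenyl)phenols to chromans and metal triflate-catalysed Markovnikov hydroalkoxylation of alkenols, neither of which has been used to choose between two hydroxyls flanking one prenyl group; no stereocentre is formed, and at −78 °C with free protic acid scavenged by the hindered pyridine the doubly benzylic bridge centre and the ketone α-centre should not be touched.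

## Compound list

1 | benzene-1,3,5-triol (phloroglucinol) | Oc1cc(O)cc(O)c1 | starting material
2 | 2-methylpropanoyl chloride (isobutyryl chloride) | CC(C)C(=O)Cl | starting material
3 | 2-methyl-1-(2,4,6-trihydroxyphenyl)propan-1-one | CC(C)C(=O)c1c(O)cc(O)cc1O | intermediate
4 | 1-bromo-3-methylbut-2-ene (prenyl bromide) | CC(C)=CCBr | starting material
5 | 2-methyl-1-[2,4,6-trihydroxy-3-(3-methylbut-2-en-1-yl)phenyl]propan-1-one | CC(C)C(=O)c1c(O)cc(O)c(CC=C(C)C)c1O | intermediate
6 | (2R)-2-methylbutanoic acid | CC[C@@H](C)C(=O)O | starting material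
7 | (2R)-2-methylbutanoyl chloride (not isolated) | CC[C@@H](C)C(=O)Cl | intermediate
8 | (2R)-2-methyl-1-(2,4,6-trihydroxyphenyl)butan-1-one | CC[C@@H](C)C(=O)c1c(O)cc(O)cc1O | intermediate
9 | (2R)-2-methyl-1-[2,4,6-trihydroxy-3-(3-methylbut-2-en-1-yl)phenyl]butan-1-one | CC[C@@H](C)C(=O)c1c(O)cc(O)c(CC=C(C)C)c1O | intermediate
10 | 6-methylheptanal | CC(C)CCCCC=O | starting material
11 | 2-methyl-1-[2,4,6-trihydroxy-3-(1-hydroxy-6-methylheptyl)-5-(3-methylbut-2-en-1-yl)phenyl]propan-1-one (benzylic carbinol, racemic, not isolated) | CC(C)C(=O)c1c(O)c(CC=C(C)C)c(O)c(C(O)CCCCC(C)C)c1O | intermediate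
12 | 2-methyl-1-[2,4,6-trihydroxy-3-(3-methylbut-2-en-1-yl)-5-[6-methyl-1-(4-methylbenzenesulfonyl)heptyl]phenyl]propan-1-one (racemic) | CC(C)C(=O)c1c(O)c(CC=C(C)C)c(O)c(C(CCCCC(C)C)S(=O)(=O)c2ccc(C)cc2)c1O | intermediate
13 | 3,5-dihydroxy-6-(6-methylheptylidene)-4-(3-methylbut-2-en-1-yl)-2-(2-methylpropanoyl)cyclohexa-2,4-dien-1-one (ortho-quinone methide of ring B, one tautomer drawn, alkene geometry open, not isolated) | CC(C)C(=O)C1=C(O)C(CC=C(C)C)=C(O)C(=CCCCCC(C)C)C1=O | intermediate
14 | (2R)-2-methyl-1-[2,4,6-trihydroxy-3-(3-methylbut-2-en-1-yl)-5-[(1R)-6-methyl-1-[2,4,6-trihydroxy-3-(3-methylbut-2-en-1-yl)-5-(2-methylpropanoyl)phenyl]heptyl]phenyl]butan-1-one | CC[C@@H](C)C(=O)c1c(O)c([C@H](CCCCC(C)C)c2c(O)c(CC=C(C)C)c(O)c(C(=O)C(C)C)c2O)c(O)c(CC=C(C)C)c1O | intermediate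
15 | (2R)-1-[5,7-dihydroxy-2,2-dimethyl-6-[(1R)-6-methyl-1-[2,4,6-trihydroxy-3-(3-methylbut-2-en-1-yl)-5-(2-methylpropanoyl)phenyl]heptyl]-3,4-dihydro-2H-chromen-8-yl]-2-methylbutan-1-one (ring A closed, ring B open, not isolated) | CC[C@@H](C)C(=O)c1c(O)c([C@H](CCCCC(C)C)c2c(O)c(CC=C(C)C)c(O)c(C(=O)C(C)C)c2O)c(O)c2c1OC(C)(C)CC2 | intermediate
16 | (2R)-1-[3-[(1S)-1-[5,7-dihydroxy-2,2-dimethyl-8-(2-methylpropanoyl)-3,4-dihydro-2H-chromen-6-yl]-6-methylheptyl]-2,4,6-trihydroxy-5-(3-methylbut-2-en-1-yl)phenyl]-2-methylbutan-1-one (ring B closed, ring A open, not isolated; same spatial arrangement at the bridge as in 14, the descriptor reads S only because the ring priorities change) | CC[C@@H](C)C(=O)c1c(O)c([C@H](CCCCC(C)C)c2c(O)c3c(c(C(=O)C(C)C)c2O)OC(C)(C)CC3)c(O)c(CC=C(C)C)c1O | intermediate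
17 | (2R)-1-[6-[(1R)-1-[5,7-dihydroxy-2,2-dimethyl-8-(2-methylpropanoyl)-3,4-dihydro-2H-chromen-6-yl]-6-methylheptyl]-5,7-dihydroxy-2,2-dimethyl-3,4-dihydro-2H-chromen-8-yl]-2-methylbutan-1-one | CC[C@@H](C)C(=O)c1c(O)c([C@H](CCCCC(C)C)c2c(O)c3c(c(C(=O)C(C)C)c2O)OC(C)(C)CC3)c(O)c2c1OC(C)(C)CC2 | target

## Step count and risks

Total step count: 7. Longest linear sequence: 5 steps (steps 1, 2, 5, 6, 7).

The three steps most likely to fail are steps 5, 6 and 7.

**Step 5 (sulfone formation).** The benzylic cation formed from carbinol 11 may be caught by a second molecule of 5 to give the symmetric ring B dimer, or the sulfinic acid may add to the prenyl alkene. The fallback sets out from 5 and 10 and comes back at 12. Aldehyde 10 is premixed with morpholine and condensed with 5 in EtOH at rt (Betti-type Mannich reaction, in which an iminium ion is the electrophile and whose product has no free ring position). This gives the Mannich base 2-methyl-1-[2,4,6-trihydroxy-3-(3-methylbut-2-en-1-yl)-5-[6-methyl-1-(morpholin-4-yl)heptyl]phenyl]propan-1-one F1. Warming F1 with TolSO2Na in AcOH at 50 °C exchanges the amine for sulfinate by elimination–addition (through quinone methide 13) and gives 12.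

**Step 6 (bridge stereocentre).** Three things can go wrong:
- The two ring oxygens flanking the exocyclic alkene of 13 can swap roles by proton shift, so the alkene geometry seen by the catalyst is not fixed.
- The phenolate of 9 can add without the catalyst.
- The sense of induction is not predictable; the pseudoenantiomer of the squaramide that leads to the drawn epimer has to be assigned by a test reaction.

The fallback is a resolution at a stage where the two aryl groups at the bridge are really different. It sets out from 9 and 12 and comes back at 15, which step 7 then carries to 17 with only ring B left to close. Compound 9 is closed with p-toluenesulfonic acid monohydrate (10 mol%) in toluene at 60 °C (ordinary Brønsted acid hydroalkoxylation) to a separable pair of chromans: (2R)-1-(5,7-dihydroxy-2,2-dimethyl-3,4-dihydro-2H-chromen-8-yl)-2-methylbutan-1-one F2 and (2R)-1-(5,7-dihydroxy-2,2-dimethyl-3,4-dihydro-2H-chromen-6-yl)-2-methylbutan-1-one F3. F2 is coupled with 12 under Na2CO3 (aq.)/CHCl3 without chiral catalyst, through 13. This gives 15 together with about an equal amount of its bridge epimer (2R)-1-[5,7-dihydroxy-2,2-dimethyl-6-[(1S)-6-methyl-1-[2,4,6-trihydroxy-3-(3-methylbut-2-en-1-yl)-5-(2-methylpropanoyl)phenyl]heptyl]-3,4-dihydro-2H-chromen-8-yl]-2-methylbutan-1-one F4. Because one aryl group is now a chroman and the other an open prenylated triol, 15 and F4 should be separable by preparative SFC on a polysaccharide chiral phase. Separating the bridge epimers of 14 or 17 themselves is unlikely to work, since their two aryl groups differ only by a remote methyl group.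

**Step 7 (proposed new ring closure).** The hydroxyl para to the acyl group may close instead and give the 6-acyl-type chroman, or tin-bound acid may cleave or scramble the doubly benzylic bridge. The fallback uses known chemistry and closes the pyran rings before the bridge is made; it sets out from 5 and 9 and comes back at 17. Compound 5 is closed with p-toluenesulfonic acid monohydrate (10 mol%) in toluene at 60 °C to 1-(5,7-dihydroxy-2,2-dimethyl-3,4-dihydro-2H-chromen-8-yl)-2-methylpropan-1-one F5 and its isomer 1-(5,7-dihydroxy-2,2-dimethyl-3,4-dihydro-2H-chromen-6-yl)-2-methylpropan-1-one F6, separated on silica. Compound 9 gives (2R)-1-(5,7-dihydroxy-2,2-dimethyl-3,4-dihydro-2H-chromen-8-yl)-2-methylbutan-1-one F2 beside (2R)-1-(5,7-dihydroxy-2,2-dimethyl-3,4-dihydro-2H-chromen-6-yl)-2-methylbutan-1-one F3 in the same way. F5 is condensed with 10 and p-toluenesulfinic acid as in step 5 to the sulfone 1-[5,7-dihydroxy-2,2-dimethyl-6-[6-methyl-1-(4-methylbenzenesulfonyl)heptyl]-3,4-dihydro-2H-chromen-8-yl]-2-methylpropan-1-one F7. F7 and F2 are joined under the step 6 conditions (with the appropriate pseudoenantiomer of the squaramide) through the quinone methide 7-hydroxy-2,2-dimethyl-6-(6-methylheptylidene)-8-(2-methylpropanoyl)-3,4-dihydro-2H-chromen-5(6H)-one F8 to give 17 directly.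

## Further compounds

F1 | step 5 | 2-methyl-1-[2,4,6-trihydroxy-3-(3-methylbut-2-en-1-yl)-5-[6-methyl-1-(morpholin-4-yl)heptyl]phenyl]propan-1-one (racemic) | CC(C)C(=O)c1c(O)c(CC=C(C)C)c(O)c(C(CCCCC(C)C)N2CCOCC2)c1O
F2 | step 6 | (2R)-1-(5,7-dihydroxy-2,2-dimethyl-3,4-dihydro-2H-chromen-8-yl)-2-methylbutan-1-one | CC[C@@H](C)C(=O)c1c(O)cc(O)c2c1OC(C)(C)CC2
F3 | step 6 | (2R)-1-(5,7-dihydroxy-2,2-dimethyl-3,4-dihydro-2H-chromen-6-yl)-2-methylbutan-1-one | CC[C@@H](C)C(=O)c1c(O)cc2OC(C)(C)CCc2c1O
F4 | step 6 | (2R)-1-[5,7-dihydroxy-2,2-dimethyl-6-[(1S)-6-methyl-1-[2,4,6-trihydroxy-3-(3-methylbut-2-en-1-yl)-5-(2-methylpropanoyl)phenyl]heptyl]-3,4-dihydro-2H-chromen-8-yl]-2-methylbutan-1-one | CC[C@@H](C)C(=O)c1c(O)c([C@@H](CCCCC(C)C)c2c(O)c(CC=C(C)C)c(O)c(C(=O)C(C)C)c2O)c(O)c2c1OC(C)(C)CC2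
F5 | step 7 | 1-(5,7-dihydroxy-2,2-dimethyl-3,4-dihydro-2H-chromen-8-yl)-2-methylpropan-1-one | CC(C)C(=O)c1c(O)cc(O)c2c1OC(C)(C)CC2
F6 | step 7 | 1-(5,7-dihydroxy-2,2-dimethyl-3,4-dihydro-2H-chromen-6-yl)-2-methylpropan-1-one | CC(C)C(=O)c1c(O)cc2OC(C)(C)CCc2c1O
F7 | step 7 | 1-[5,7-dihydroxy-2,2-dimethyl-6-[6-methyl-1-(4-methylbenzenesulfonyl)heptyl]-3,4-dihydro-2H-chromen-8-yl]-2-methylpropan-1-one (racemic) | CC(C)C(=O)c1c(O)c(C(CCCCC(C)C)S(=O)(=O)c2ccc(C)cc2)c(O)c2c1OC(C)(C)CC2
F8 | step 7 | 7-hydroxy-2,2-dimethyl-6-(6-methylheptylidene)-8-(2-methylpropanoyl)-3,4-dihydro-2H-chromen-5(6H)-one | CC(C)C(=O)C1=C(O)C(=CCCCCC(C)C)C(=O)C2=C1OC(C)(C)CC2
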